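(The runs were generated by integration for substances that don't exist; noise was put on by code.)

In a one-step world each L begins one chain and each J takes one E, so, counting in fractions of the E charged, chain length is a plain division.

common to all: E 20 mM (fed, over 30 s)

|  | J | L | remark | time |
|---|---|---|---|---|
| ochre | 1 mM | 1 mol% | the very flask that is asked about, followed so far |  |
| green | 1 mM | 0.67 mol% | run made earlier |  |
| flask | 1.00 mM | 1 mol% |  | 15 min |

- ochre (time / min: G / %, E / %): 0.833: 4, 89; 1.50: 19, 72; 2.50: 46, 52; 3.00: 57, 40; 4.00: 69, 21; 5.00: 78, 17
- green (time / min: G / %, E / %): 0.500: 1, 97; 0.833: 4, 90; 1.33: 9, 83; 2.00: 23, 69; 4.00: 58, 37; 6.00: 77, 17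

(scatter of a reading: 2 percentage points)

- the average divides the monomer in chains by the number of chains begun, living and dead together
- the earlier runs were read with a standard deviation of 2 percentage points
- the earlier runs do not show the number of chains; that part of a forecast is a guess

- average number of monomer units in a chain (chains begun, living or dead) at 15 min
- part of the E that has reacted at 15 min

In the flask J is 5.00% of the charge and L is 1 mol%. I took one minus the J share, divided by the L loading, as the target degree of polymerisation, 95.0.

Turned round, if J began the chains, the same division would give 19.0, a factor 5.00 away. I held two readings against that. Ochre and green have equal J and differ in L, and at 4.00 min ochre, with L at 1 mol%, read E 21%, below the 37% of green, with L at 0.67 mol%; that ties L to the rate, though the runs do not show the number of chains. If J began chains, the E it took should grow into G, but the ochre gap between charge and E plus G read 5.00% at 5.00 min, about the J share. So I committed, as a guess, to chains begun by L, with a length somewhat under 95.0 if E stays free.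

The forecast gave 20 and 98%, reckoning “if all J starts one chain”, and my length differs from it.

The flask gave 92.2 and 94.4%.

    G + Q → E + Q, rate k1*[Q] as long as [G] is above zero (k = 0.0680 s⁻¹)
    E + Q → G + Q, rate k2*[Q]*[E] (k = 61.0 M⁻¹ s⁻¹)
    E + X → Q + G (k = 5.60 M⁻¹ s⁻¹)
    J + E → D (k = 7.30 M⁻¹ s⁻¹)
    L ⇌ X (K = 0.680, k = 0.0100 s⁻¹)

The flask's 92.2 lay under 95.0, with 5.6% of its E still free. The same division on the neighbour flask with 8.0 mM of E, where the loading of L is unchanged and the J share is 12.5%, gives 87.5. Taking off the 16% of E still free there brings it to 71.3. That neighbour flask gave a chain length of 73.1, with 83.8% of its E reacted.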